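Rings A and B of the target share one pattern. The tether carbon C6 lies para to the methyl-bearing C3, and C2 and C4, which flank C3, carry oxygen. This is a 5-alkyl-2-methylresorcinol, so both rings are cut back to a cyclohexane-1,3-dione built from an ethyl enone and malonate. One operation on the linear C23 bis(enone) 5 (two ethyl ketones, two E-alkenes, thirteen CH2 groups between the β-carbons) adds two malonates and closes both six-membered rings, forming four C–C bonds. The ester left on C1 is kept as a control element for aromatisation and for single O-methylation. The C1 and C5 oxygens follow by oxidation.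

Key step: step 4

Remark on structure: the target has no stereocentre, and ring B is drawn as one of two degenerate 2,5-dihydroxyquinone tautomers.
Remark on numbering: ring A is the methoxy ring and ring B the dihydroxy ring. Target locants are C1 (C=O), C2 (OMe or OH), C3 (CH3), C4 (C=O), C5 (OH) and C6 (tether). In 8–11, C1 is the ester-bearing carbon. Once CO2 is lost, the local mirror plane through C3 and C6 returns, and ring A is then numbered so that OMe sits on C2.

Step 1
Reactants: 1 ω-pentadecalactone (oxacyclohexadecan-2-one)
Product: 2 pentadecane-1,15-diol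
Conditions: LiAlH4, THF, 0 °C to reflux; H2O/aq NaOH work-up
Reagents that add atoms: none
Why: Hydride reduction of a lactone opens the ring to the α,ω-diol, and no other functional group is present.

Step 2
Reactants: 2 pentadecane-1,15-diol
Product: 3 pentadecanedial
Conditions: TEMPO (cat.), PhI(OAc)2 (2.2 equiv), CH2Cl2, rt
Reagents that add atoms: none
Why: The oxoammonium (TEMPO) oxidation of primary alcohols stops at the aldehyde in dry CH2Cl2 and runs at room temperature, where the waxy diol stays in solution.

Step 3
Reactants: 3 pentadecanedial; 4 diethyl (2-oxobutyl)phosphonate (2.4 equiv)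
Product: 5 (4E,19E)-tricosa-4,19-diene-3,21-dione
Conditions: LiCl, iPr2NEt, MeCN/THF, rt
Reagents that add atoms: none
Why: A twofold Horner–Wadsworth–Emmons olefination with a stabilised β-ketophosphonate anion gives E-enones, and the weak amine base with LiCl avoids aldol self-condensation of the enolisable dialdehyde.

Step 4
Reactants: 5 (4E,19E)-tricosa-4,19-diene-3,21-dione; 6 dimethyl malonate (2.6 equiv)
Product: 8 dimethyl 6,6'-(tridecane-1,13-diyl)bis(3-methyl-2,4-dioxocyclohexane-1-carboxylate) (epimers and enol forms), via bis-Michael adduct 7 (not isolated)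
Conditions: NaOMe (2.4 equiv), MeOH/THF, reflux; then aq HCl, 0 °C
Reagents that add atoms: none
Why: Sodiomalonate adds 1,4 to C5 and C19 of 5 to give 7, proton transfer then moves each ketone enolate to the CH2 of the ethyl group, and that carbon attacks one malonate ester with loss of methoxide (Michael addition followed by an intramolecular Claisen, Dieckmann-type, condensation). The closest known reaction type is the malonate/alk-3-en-2-one annulation to 5-alkylcyclohexane-1,3-diones (dihydroresorcylates), which also runs with ethyl alkenyl ketones. Each of the two rings closes by a 6-(enolexo)-exo-trig acyl substitution, and the two ends, thirteen CH2 groups apart, react independently. The new stereocentres (C1, C3 and C6 of each ring) are not controlled: C1 and C3 epimerise through enols, the remote C6/C6' pair forms without induction, and all six are erased in step 5. The step needs the correct enolate and a single alkylation per malonate: the tether-side enolate could only close a four-membered ring while the ethyl-side one reaches the ester through six atoms, and excess malonate plus fast ring closure keeps an adduct from adding to a second enone. Deprotonation of C3–H between the two ketones makes the sequence irreversible, which is why a full equivalent of NaOMe per ring is used.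

Step 5
Reactants: 8 dimethyl 6,6'-(tridecane-1,13-diyl)bis(3-methyl-2,4-dioxocyclohexane-1-carboxylate)
Product: 9 dimethyl 6,6'-(tridecane-1,13-diyl)bis(2,4-dihydroxy-3-methylbenzoate)
Conditions: I2 (20 mol % per ring), DMSO, 80–90 °C
Reagents that add atoms: none
Why: Iodine-catalysed oxidative aromatisation (enol iodination, loss of HI, tautomerisation, DMSO re-oxidising HI) is a known route from 2,4-dioxocyclohexanecarboxylates to resorcylates; iodination at the blocked C3 is reversible, the excess oxidant lets both rings go to completion, and the C1 ester protects the product arene from further halogenation.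

Step 6
Reactants: 9 dimethyl 6,6'-(tridecane-1,13-diyl)bis(2,4-dihydroxy-3-methylbenzoate)
Product: 10 methyl 6-{13-[3,5-dihydroxy-2-(methoxycarbonyl)-4-methylphenyl]tridecyl}-2-hydroxy-4-methoxy-3-methylbenzoate
Conditions: MeI (1.0 equiv), K2CO3 (1.0 equiv), acetone, reflux; chromatography, recovered 9 recycled
Reagents that add atoms: iodomethane, CI
Why: In this Williamson O-methylation both 2-OH groups are hydrogen-bonded to the ester carbonyl, so only 4-OH and 4'-OH compete; the desymmetrisation is therefore a two-site statistical event, capped at half of the material per pass, and it places the methyl group on an oxygen flanking C3.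

Step 7
Reactants: 10 mono-4-O-methyl bis(resorcylate)
Product: 12 5-[13-(3-hydroxy-5-methoxy-4-methylphenyl)tridecyl]-2-methylbenzene-1,3-diol, via diacid 11 (not isolated)
Conditions: 5 M aq NaOH, MeOH, reflux, N2; then 6 M HCl, 1,4-dioxane, reflux
Reagents that add atoms: none
Why: Saponification gives electron-rich salicylic acids that undergo protodecarboxylation by ipso-protonation on heating in acid, and the aryl methyl ether and alkyl tether are inert to both media.

Step 8
Reactants: 12 5-[13-(3-hydroxy-5-methoxy-4-methylphenyl)tridecyl]-2-methylbenzene-1,3-diol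
Product: 13 2-hydroxy-6-[13-(5-methoxy-4-methyl-3,6-dioxocyclohexa-1,4-dien-1-yl)tridecyl]-3-methylcyclohexa-2,5-diene-1,4-dione
Conditions: (KSO3)2NO (5 equiv), KH2PO4 buffer, H2O/acetone, rt
Reagents that add atoms: potassium nitrosodisulfonate (KSO3)2NO, [K+].[K+].[O]N(S(=O)(=O)[O-])S(=O)(=O)[O-]
Why: The Teuber oxidation turns a phenol with a free para C–H into the p-quinone; in ring A the only phenol (on C4) sends the new carbonyl to C1 between OMe and the tether, and in ring B both phenols lead to the same hydroxyquinone.

Step 9
Reactants: 13 methoxyquinone/hydroxyquinone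
Product: 15 heptaacetate (ring A 1,4,5-triacetoxy-2-methoxy-3-methyl; ring B 1,2,4,5-tetraacetoxy-3-methyl), via acetoxyquinone 14 (not isolated)
Conditions: Ac2O, H2SO4 (cat.), 0 °C to rt
Reagents that add atoms: acetic anhydride, CC(=O)OC(C)=O
Why: In the Thiele–Winter acetoxylation the acid-activated quinone takes up acetate at its only C–H carbon, C5, by conjugate addition to the C1 carbonyl, which the C2 oxygen does not deactivate; enolisation and acetylation then trap the arene, ring B reacting after acetylation of its OH.

Step 10
Reactants: 15 heptaacetate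
Product: 17 2,5-dihydroxy-3-[13-(2-hydroxy-5-methoxy-4-methyl-3,6-dioxocyclohexa-1,4-dien-1-yl)tridecyl]-6-methylcyclohexa-2,5-diene-1,4-dione (target), via heptaol 16 (not isolated)
Conditions: K2CO3, MeOH/THF, N2, rt; then air; then 1 M HCl
Reagents that add atoms: none
Why: Base-catalysed methanolysis of the aryl acetates frees two very electron-rich hydroquinones that autoxidise to the hydroxy-p-quinones, and in methanol any addition–elimination at the C2 methoxy carbon is degenerate, so the methyl ether of ring A is retained.

Compound list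
1 | ω-pentadecalactone (oxacyclohexadecan-2-one) | O=C1CCCCCCCCCCCCCCO1 | starting material
2 | pentadecane-1,15-diol | OCCCCCCCCCCCCCCCO | intermediate
3 | pentadecanedial | O=CCCCCCCCCCCCCCC=O | intermediate
4 | diethyl (2-oxobutyl)phosphonate | CCC(=O)CP(=O)(OCC)OCC | starting material
5 | (4E,19E)-tricosa-4,19-diene-3,21-dione | CCC(=O)/C=C/CCCCCCCCCCCCC/C=C/C(=O)CC | intermediate
6 | dimethyl malonate | COC(=O)CC(=O)OC | starting material
7 | tetramethyl 2,2'-(3,21-dioxotricosane-5,19-diyl)dipropanedioate (bis-Michael adduct, stereoisomer mixture) | CCC(=O)CC(C(C(=O)OC)C(=O)OC)CCCCCCCCCCCCCC(CC(=O)CC)C(C(=O)OC)C(=O)OC | intermediate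
8 | dimethyl 6,6'-(tridecane-1,13-diyl)bis(3-methyl-2,4-dioxocyclohexane-1-carboxylate) (epimers and enol forms) | COC(=O)C1C(=O)C(C)C(=O)CC1CCCCCCCCCCCCCC1CC(=O)C(C)C(=O)C1C(=O)OC | intermediate
9 | dimethyl 6,6'-(tridecane-1,13-diyl)bis(2,4-dihydroxy-3-methylbenzoate) | COC(=O)c1c(O)c(C)c(O)cc1CCCCCCCCCCCCCc1cc(O)c(C)c(O)c1C(=O)OC | intermediate
10 | methyl 6-{13-[3,5-dihydroxy-2-(methoxycarbonyl)-4-methylphenyl]tridecyl}-2-hydroxy-4-methoxy-3-methylbenzoate | COC(=O)c1c(O)c(C)c(OC)cc1CCCCCCCCCCCCCc1cc(O)c(C)c(O)c1C(=O)OC | intermediate
11 | 6-[13-(2-carboxy-3,5-dihydroxy-4-methylphenyl)tridecyl]-2-hydroxy-4-methoxy-3-methylbenzoic acid | OC(=O)c1c(O)c(C)c(OC)cc1CCCCCCCCCCCCCc1cc(O)c(C)c(O)c1C(=O)O | intermediate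
12 | 5-[13-(3-hydroxy-5-methoxy-4-methylphenyl)tridecyl]-2-methylbenzene-1,3-diol | COc1cc(CCCCCCCCCCCCCc2cc(O)c(C)c(O)c2)cc(O)c1C | intermediate
13 | 2-hydroxy-6-[13-(5-methoxy-4-methyl-3,6-dioxocyclohexa-1,4-dien-1-yl)tridecyl]-3-methylcyclohexa-2,5-diene-1,4-dione | COC1=C(C)C(=O)C=C(CCCCCCCCCCCCCC2=CC(=O)C(C)=C(O)C2=O)C1=O | intermediate
14 | ring-B 2-O-acetate of 13 | COC1=C(C)C(=O)C=C(CCCCCCCCCCCCCC2=CC(=O)C(C)=C(OC(C)=O)C2=O)C1=O | intermediate
15 | heptaacetate: 1,4,5-triacetoxy-2-methoxy-3-methylbenzene (ring A) and 1,2,4,5-tetraacetoxy-3-methylbenzene (ring B) joined C6 to C6' by (CH2)13 | COc1c(C)c(OC(C)=O)c(OC(C)=O)c(CCCCCCCCCCCCCc2c(OC(C)=O)c(OC(C)=O)c(C)c(OC(C)=O)c2OC(C)=O)c1OC(C)=O | intermediate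
16 | heptaol: 1,4,5-trihydroxy-2-methoxy-3-methylbenzene (ring A) and 1,2,4,5-tetrahydroxy-3-methylbenzene (ring B) joined C6 to C6' by (CH2)13 | COc1c(C)c(O)c(O)c(CCCCCCCCCCCCCc2c(O)c(O)c(C)c(O)c2O)c1O | intermediate
17 | 2,5-dihydroxy-3-[13-(2-hydroxy-5-methoxy-4-methyl-3,6-dioxocyclohexa-1,4-dien-1-yl)tridecyl]-6-methylcyclohexa-2,5-diene-1,4-dione (CNP0107579.0) | COC1=C(C)C(=O)C(O)=C(CCCCCCCCCCCCCC2=C(O)C(=O)C(C)=C(O)C2=O)C1=O | target

Total step count: 10. Longest linear sequence: 10 steps (1 to 17).

Steps most likely to fail

Step 4.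
- What may go wrong: reaction at only one terminus, reversal of the Michael addition, base-induced migration of the double bond out of conjugation, or a second Michael addition of an adduct onto another chain end, which would give oligomers.
- Fallback: the donor and acceptor roles are exchanged, so each ring is built from the other pair of fragments. It sets out from 3. Wittig olefination with Ph3P=CHCO2Me in CH2Cl2 should give dimethyl (2E,17E)-nonadeca-2,17-dienedioate F1.
- NaOMe in MeOH with methyl 3-oxopentanoate then adds the keto ester C2 to both enoates, giving dimethyl 3,17-bis(1-methoxy-1,3-dioxopentan-2-yl)nonadecanedioate F2.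
- The ethyl-side carbon of F2 closes on the chain ester by the same six-membered Claisen mode. The detour comes back to the route at 8.

Step 9.
- What may go wrong: slow conjugate addition of acetate to trisubstituted, donor-bearing quinones, which leaves time for acid-induced tautomerisation towards quinone methides, polymerisation or loss of the methyl ether.
- Fallback: the acid-mediated C–O bond formation is replaced by nucleophilic epoxidation. It sets out from 13. BnBr and K2CO3 in DMF cap the ring B hydroxyl to give 2-(benzyloxy)-6-[13-(5-methoxy-4-methyl-3,6-dioxocyclohexa-1,4-dien-1-yl)tridecyl]-3-methylcyclohexa-2,5-diene-1,4-dione F3.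
- H2O2 and Na2CO3 in aqueous dioxane epoxidise the electron-poorer C5=C6 bond of each ring to give the bis(epoxide) F4.
- H2SO4 on silica gel in CH2Cl2 opens each epoxide with loss of the C5 proton, the known quinone epoxide to hydroxyquinone isomerisation. This gives the ring-B 2-O-benzyl ether of the target F5.
- H2 over Pd on carbon (Pd/C) removes the benzyl group and reduces both quinones. The detour comes back to the route at 16, which is aired as in step 10.

Step 5.
- What may go wrong: iodination stalling at the blocked C3, iodination of the product arene, or partial loss of the ester in hot DMSO. Each would give mixtures in which only one ring is aromatic.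
- Fallback: the ester is removed first and the dehydrogenation is done with a metal oxidant. It sets out from 8. Aqueous NaOH and then hot HCl give 6,6'-(tridecane-1,13-diyl)bis(3-methyl-2,4-dioxocyclohexane-1-carboxylic acid) F6, which loses CO2 to give 5,5'-(tridecane-1,13-diyl)bis(2-methylcyclohexane-1,3-dione) F7.
- Hg(OAc)2 and NaOAc in refluxing AcOH, the known dehydrogenation of 2-alkylcyclohexane-1,3-diones, give 5,5'-(tridecane-1,13-diyl)bis(2-methylbenzene-1,3-diol) F8.
- One equivalent of MeI with K2CO3 in acetone methylates one of the four equivalent hydroxyls. The detour comes back to the route at 12.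

Further compounds
F1 | step 4 | dimethyl (2E,17E)-nonadeca-2,17-dienedioate | COC(=O)/C=C/CCCCCCCCCCCCC/C=C/C(=O)OC
F2 | step 4 | dimethyl 3,17-bis(1-methoxy-1,3-dioxopentan-2-yl)nonadecanedioate | CCC(=O)C(C(=O)OC)C(CC(=O)OC)CCCCCCCCCCCCCC(CC(=O)OC)C(C(=O)OC)C(=O)CC
F3 | step 9 | 2-(benzyloxy)-6-[13-(5-methoxy-4-methyl-3,6-dioxocyclohexa-1,4-dien-1-yl)tridecyl]-3-methylcyclohexa-2,5-diene-1,4-dione | COC1=C(C)C(=O)C=C(CCCCCCCCCCCCCC2=CC(=O)C(C)=C(OCc3ccccc3)C2=O)C1=O
F4 | step 9 | bis(epoxide) of F3 at C5–C6 and C5'–C6' (two 7-oxabicyclo[4.1.0]hept-3-ene-2,5-dione units, diastereomer mixture) | COC1=C(C)C(=O)C2OC2(CCCCCCCCCCCCCC34OC3C(=O)C(C)=C(OCc3ccccc3)C4=O)C1=O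
F5 | step 9 | ring-B 2-O-benzyl ether of the target | COC1=C(C)C(=O)C(O)=C(CCCCCCCCCCCCCC2=C(O)C(=O)C(C)=C(OCc3ccccc3)C2=O)C1=O
F6 | step 5 | 6,6'-(tridecane-1,13-diyl)bis(3-methyl-2,4-dioxocyclohexane-1-carboxylic acid) | OC(=O)C1C(=O)C(C)C(=O)CC1CCCCCCCCCCCCCC1CC(=O)C(C)C(=O)C1C(=O)O
F7 | step 5 | 5,5'-(tridecane-1,13-diyl)bis(2-methylcyclohexane-1,3-dione) | CC1C(=O)CC(CC1=O)CCCCCCCCCCCCCC1CC(=O)C(C)C(=O)C1
F8 | step 5 | 5,5'-(tridecane-1,13-diyl)bis(2-methylbenzene-1,3-diol) | Cc1c(O)cc(cc1O)CCCCCCCCCCCCCc1cc(O)c(C)c(O)c1
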